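**Assumptions:** A preparative chiral-SFC separation is counted as one step, and compounds carried on crude in the same operation are treated as not isolated. α/β mean below/above the pyran ring in the usual flavan drawing (O1 top, C2 right). The target is read as upper unit 2R,3R,4S and lower unit 2S,3R,4R.

## Retrosynthetic overview

1. Target ⇒ benzyl/diphenylmethylene/phenylboronate-protected dimer. The interflavanyl C4–C6 bond is cut homolytically into a C4 benzylic radical (from trivalent-titanium opening of a 2,3-cis flav-3-ene epoxide) and an aryl–nickel unit (from the 6-iodo lower unit).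
2. Both halves come from the two enantiomers of one racemic flav-3-ene. The (S)-enantiomer gives the syn epoxide via the anti bromohydrin. The (R)-enantiomer gives the OsO4 diol (anti to aryl), masked as a phenylboronate and iodinated at C6.
3. The flav-3-ene (pyran ring C) is made in one step from a ring A phenol and a ring B cinnamaldehyde by boron-templated ortho-aldol, ortho-quinone methide formation and oxa-6π ring closure.
4. The ring A phenol comes from catechol (ketal, ortho-lithiation/borylation/oxidation). The ring B enal comes from 4-iodophenol and acrolein (benzylation, Heck).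
5. Ring order: rings A and B are bought as benzenes, ring C of both units is closed once (step 5), and the epoxide and dioxaborolane rings are added last.

## Route

Step 1
Reactants: 1 catechol
Product: 2 2,2-diphenyl-1,3-benzodioxole
Conditions: Ph2CCl2 (1.1 equiv), neat, 170 °C, 30 min
Reagents that add atoms: dichlorodiphenylmethane, ClC(Cl)(c1ccccc1)c1ccccc1
Why: Double O-alkylation of the catechol by the gem-dichloride (ketalisation) gives a hydrogenolysable ketal that has no acetal hydrogen and so tolerates the lithiation that follows.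

Step 2
Reactants: 2 2,2-diphenyl-1,3-benzodioxole
Product: 5 2,2-diphenyl-1,3-benzodioxol-4-ol, via aryllithium 3 (not isolated), via dimethyl arylboronate 4 (not isolated)
Conditions: n-BuLi, TMEDA, THF, 0 °C; B(OMe)3, −78 °C to rt; AcOH, H2O2 (30%), 0 °C to rt
Reagents that add atoms: hydrogen peroxide, OO
Why: Directed ortho-metalation next to the ring oxygen, borylation and oxidative boron-to-oxygen aryl migration install the third oxygen of ring A as the only free phenol.

Step 3
Reactants: 6 4-iodophenol
Product: 7 1-(benzyloxy)-4-iodobenzene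
Conditions: BnBr, K2CO3, acetone, reflux
Reagents that add atoms: benzyl bromide, BrCc1ccccc1
Why: Williamson etherification masks the ring B phenol, which would otherwise make the later 2-aryl-chromene C2–O bond labile.

Step 4
Reactants: 7 1-(benzyloxy)-4-iodobenzene; 8 acrolein
Product: 9 (E)-3-[4-(benzyloxy)phenyl]prop-2-enal
Conditions: Pd(OAc)2 (2 mol%), n-Bu4NCl, NaHCO3, DMF, 40 °C
Reagents that add atoms: none
Why: Jeffery-type Mizoroki–Heck arylation of acrolein; syn insertion and syn β-hydride elimination give the E enal.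

Step 5
Reactants: 5 2,2-diphenyl-1,3-benzodioxol-4-ol; 9 (E)-3-[4-(benzyloxy)phenyl]prop-2-enal
Product: 12 rac-2-[4-(benzyloxy)phenyl]-7,8-(diphenylmethylenedioxy)-2H-chromene (racemic flav-3-ene), via dioxaborinine 10 (not isolated), via ortho-quinone methide 11 (not isolated)
Conditions: PhB(OH)2 (1.1 equiv), EtCO2H (0.3 equiv), toluene, reflux, Dean–Stark
Reagents that add atoms: none
Why: Phenylboronic-acid-templated ortho-specific aldol addition of the phenol to the enal gives 10, which fragments thermally to 11 and closes by oxa-6π electrocyclisation to the chromene; C2 is formed racemic.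

Step 6
Reactants: 12 racemic flav-3-ene
Product: 13 (S)-2-[4-(benzyloxy)phenyl]-7,8-(diphenylmethylenedioxy)-2H-chromene (2α-aryl) and 14 its (R)-enantiomer (2β-aryl)
Conditions: preparative chiral SFC (Chiralpak AD-H, CO2/2-propanol), 35 °C
Reagents that add atoms: none
Why: Chromatographic resolution on a chiral stationary phase fixes C2 of both halves, and both enantiomers are used (13 for the upper unit, 14 for the lower); the assignment is checked by X-ray anomalous dispersion on iodide 17.

Step 7
Reactants: 14 (R)-flav-3-ene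
Product: 16 (2S,3R,4R)-2-[4-(benzyloxy)phenyl]-7,8-(diphenylmethylenedioxy)chromane-3,4-diol 3,4-O-phenylboronate (2β-aryl, 3α,4α-O), via osmate ester 15 (not isolated)
Conditions: OsO4 (2 mol%), NMO, PhB(OH)2, CH2Cl2, rt
Reagents that add atoms: osmium tetroxide, O=[Os](=O)(=O)=O; N-methylmorpholine N-oxide, C[N+]1([O-])CCOCC1; phenylboronic acid, OB(O)c1ccccc1
Why: Catalytic syn-dihydroxylation (Narasaka boronate variant of the Upjohn reaction) adds both oxygens to the face opposite the 2-aryl group, setting C3 and C4 as the 2,3-trans-3,4-cis pair, and the hexavalent-osmium ester 15 is transesterified in the flask so the diol emerges already masked.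

Step 8
Reactants: 16 lower-unit phenylboronate
Product: 17 6-iodo derivative of 16, (2S,3R,4R)
Conditions: NIS, MeCN, 0 °C to rt, dark
Reagents that add atoms: N-iodosuccinimide, O=C1CCC(=O)N1I
Why: Electrophilic aromatic iodination goes to C6, which is para to the pyran oxygen and ortho to a dioxole oxygen and is the only unhindered doubly activated position; no stereocentre is touched.

Step 9
Reactants: 13 (S)-flav-3-ene
Product: 19 (2R,3R,4R)-2-[4-(benzyloxy)phenyl]-3,4-epoxy-7,8-(diphenylmethylenedioxy)chromane (2α-aryl, 3α,4α-epoxide, 2,3-cis), via bromohydrin 18 (not isolated)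
Conditions: NBS, THF/H2O (4:1), 0 °C; then NaOH (2 M aq), 0 °C; crude used at once
Reagents that add atoms: water, O
Why: Bromonium formation anti to the 2-aryl group and anti attack of water at benzylic C4 give the 2,3-trans-3,4-trans bromohydrin, whose alkoxide closes by intramolecular SN2 with inversion at C3 (halohydrin epoxide synthesis), placing the epoxide on the aryl face, which direct epoxidation would not do.

Step 10
Reactants: 19 cis-epoxide (1.5 equiv); 17 aryl iodide
Product: 21 protected dimer (upper unit 2α-aryl, 3α-OH, 4β-aryl with the 3-OH free; lower unit (2S,3R,4R) boronate, joined C4→C6), via titanoxy benzylic radical 20 (not isolated)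
Conditions: NiCl2(dme) (10 mol%), 2,2'-bipyridine (10 mol%), Cp2TiCl2 (20 mol%), Mn (2.5 equiv), Et3N·HCl (2 equiv), DMPU, rt
Reagents that add atoms: none
Why: Nickel/titanocene reductive cross-electrophile coupling of an epoxide with an aryl halide: Cp2TiCl (trivalent titanium, made by Mn) opens the benzylic C4–O bond homolytically (Nugent–RajanBabu) to radical 20, which is captured by the aryl–nickel species from 17 on the face anti to both the 3-O–Ti group and the 2-aryl group, so the C4–C6 bond forms 3,4-trans (4β) while C3 keeps its oxygen with its configuration.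

Step 11
Reactants: 21 protected dimer
Product: 23 target, via hexaphenol phenylboronate 22 (not isolated)
Conditions: H2 (1 atm), Pd(OH)2/C, EtOAc/THF, rt; filter; MeOH/H2O, rt; Sephadex LH-20
Reagents that add atoms: none
Why: Hydrogenolysis cleaves the two aryl benzyl ethers and the two diphenylmethylene ketals in aprotic solvent while the benzylic 3,4-diol stays tied up as the boronate so its C4–O bond is not reduced, and aqueous methanol then solvolyses the boronate; no stereocentre is touched.

## Compound list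

1 | catechol | Oc1ccccc1O | starting material
2 | 2,2-diphenyl-1,3-benzodioxole | c1ccc2OC(c3ccccc3)(c3ccccc3)Oc2c1 | intermediate
3 | 4-lithio-2,2-diphenyl-1,3-benzodioxole | [Li]c1cccc2OC(c3ccccc3)(c3ccccc3)Oc12 | intermediate
4 | dimethyl (2,2-diphenyl-1,3-benzodioxol-4-yl)boronate | COB(OC)c1cccc2OC(c3ccccc3)(c3ccccc3)Oc12 | intermediate
5 | 2,2-diphenyl-1,3-benzodioxol-4-ol | Oc1cccc2OC(c3ccccc3)(c3ccccc3)Oc12 | intermediate
6 | 4-iodophenol | Oc1ccc(I)cc1 | starting material
7 | 1-(benzyloxy)-4-iodobenzene | Ic1ccc(OCc2ccccc2)cc1 | intermediate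
8 | acrolein | C=CC=O | starting material
9 | (E)-3-[4-(benzyloxy)phenyl]prop-2-enal | O=C/C=C/c1ccc(OCc2ccccc2)cc1 | intermediate
10 | 2-phenyl-4H-1,3,2-benzodioxaborinine adduct of 5 and 9 (4-styryl, racemic) | B1(c2ccccc2)Oc2c(ccc3OC(c4ccccc4)(c4ccccc4)Oc23)C(/C=C/c2ccc(OCc3ccccc3)cc2)O1 | intermediate
11 | ortho-quinone methide (6-cinnamylidene-cyclohexadienone fused to the diphenyldioxole) | O=C1C(=C/C=C/c2ccc(OCc3ccccc3)cc2)C=CC2=C1OC(c1ccccc1)(c1ccccc1)O2 | intermediate
12 | rac-2-[4-(benzyloxy)phenyl]-7,8-(diphenylmethylenedioxy)-2H-chromene | C(c1ccccc1)Oc1ccc(cc1)C1C=Cc2ccc3OC(c4ccccc4)(c4ccccc4)Oc3c2O1 | intermediate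
13 | (S)-2-[4-(benzyloxy)phenyl]-7,8-(diphenylmethylenedioxy)-2H-chromene | C(c1ccccc1)Oc1ccc(cc1)[C@@H]1C=Cc2ccc3OC(c4ccccc4)(c4ccccc4)Oc3c2O1 | intermediate
14 | (R)-2-[4-(benzyloxy)phenyl]-7,8-(diphenylmethylenedioxy)-2H-chromene | C(c1ccccc1)Oc1ccc(cc1)[C@H]1C=Cc2ccc3OC(c4ccccc4)(c4ccccc4)Oc3c2O1 | intermediate
15 | cyclic 3,4-osmate ester of the (2S,3R,4R)-diol | C(c1ccccc1)Oc1ccc(cc1)[C@H]1[C@@H]2O[Os](=O)(=O)O[C@@H]2c2ccc3OC(c4ccccc4)(c4ccccc4)Oc3c2O1 | intermediate
16 | (2S,3R,4R)-2-[4-(benzyloxy)phenyl]-7,8-(diphenylmethylenedioxy)chromane-3,4-diol 3,4-O-phenylboronate | C(c1ccccc1)Oc1ccc(cc1)[C@H]1[C@@H]2OB(c3ccccc3)O[C@@H]2c2ccc3OC(c4ccccc4)(c4ccccc4)Oc3c2O1 | intermediate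
17 | 6-iodo-(2S,3R,4R)-2-[4-(benzyloxy)phenyl]-7,8-(diphenylmethylenedioxy)chromane-3,4-diol 3,4-O-phenylboronate | C(c1ccccc1)Oc1ccc(cc1)[C@H]1[C@@H]2OB(c3ccccc3)O[C@@H]2c2cc(I)c3OC(c4ccccc4)(c4ccccc4)Oc3c2O1 | intermediate
18 | (2R,3S,4R)-3-bromo-2-[4-(benzyloxy)phenyl]-7,8-(diphenylmethylenedioxy)chroman-4-ol (2α-aryl, 3β-Br, 4α-OH) | C(c1ccccc1)Oc1ccc(cc1)[C@@H]1[C@@H](Br)[C@H](O)c2ccc3OC(c4ccccc4)(c4ccccc4)Oc3c2O1 | intermediate
19 | (2R,3R,4R)-2-[4-(benzyloxy)phenyl]-3,4-epoxy-7,8-(diphenylmethylenedioxy)chromane | C(c1ccccc1)Oc1ccc(cc1)[C@@H]1[C@@H]2O[C@@H]2c2ccc3OC(c4ccccc4)(c4ccccc4)Oc3c2O1 | intermediate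
20 | C4 benzylic radical with 3α-O–TiCp2Cl (cyclopentadienyl rings drawn σ-bonded) | C(c1ccccc1)Oc1ccc(cc1)[C@@H]1[C@H](O[Ti](Cl)(C2C=CC=C2)C2C=CC=C2)[CH]c2ccc3OC(c4ccccc4)(c4ccccc4)Oc3c2O1 | intermediate
21 | protected dimer: upper 2α-(4-benzyloxyphenyl)-3α-hydroxy-4β-aryl flavan, lower (2S,3R,4R)-boronate, C4→C6 linked | C(c1ccccc1)Oc1ccc(cc1)[C@@H]1[C@H](O)[C@@H](c2cc3c(c4OC(c5ccccc5)(c5ccccc5)Oc24)O[C@@H](c2ccc(OCc4ccccc4)cc2)[C@@H]2OB(c4ccccc4)O[C@H]32)c2ccc3OC(c4ccccc4)(c4ccccc4)Oc3c2O1 | intermediate
22 | target with the lower 3,4-diol still as phenylboronate (same configuration as 23) | Oc1ccc(cc1)[C@@H]1[C@H](O)[C@@H](c2cc3c(c(O)c2O)O[C@@H](c2ccc(O)cc2)[C@@H]2OB(c4ccccc4)O[C@H]32)c2ccc(O)c(O)c2O1 | intermediate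
23 | (2R,3R,4S)-2-(4-hydroxyphenyl)-4-[(2S,3R,4R)-3,4,7,8-tetrahydroxy-2-(4-hydroxyphenyl)chroman-6-yl]chromane-3,7,8-triol | Oc1ccc([C@H]2Oc3c(ccc(O)c3O)[C@H](c3cc4c(c(O)c3O)O[C@@H](c3ccc(O)cc3)[C@H](O)[C@@H]4O)[C@H]2O)cc1 | target

## Step count and risks

Total steps: 11. Longest linear sequence: 8 (steps 1, 2, 5, 6, 7, 8, 10, 11).

**Step 10 (most likely to fail).** Radical 20 may be reduced back to flavene 13 by a second trivalent titanium, the electron-rich epoxide may rearrange to the flavan-3-one, and the hindered electron-rich iodide may add slowly to nickel. The fallback replaces the radical coupling by a polar one. It sets out from epoxide 19 and the non-iodinated boronate 16. Epoxide 19 is opened at C4 with phenylmethanethiol (cat. Et3N, THF, 0 °C, SN2 with inversion) to (2R,3S,4S)-4β-benzylsulfanyl-2-[4-(benzyloxy)phenyl]-7,8-(diphenylmethylenedioxy)chroman-3-ol F1. This thioether is activated with AgBF4 (THF, 0 °C) in the presence of 16, whose C6 attacks the C4 cation anti to the 3-OH. This returns to the route at 21.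

**Step 9.** Water may attack the open C4 cation from both faces (only the trans bromohydrin closes), and the epoxide is very acid-labile. The fallback replaces the halohydrin sequence by catalyst-controlled oxygen-atom transfer. It sets out from 13 and uses Jacobsen–Katsuki epoxidation with (R,R)-[N,N'-bis(3,5-di-tert-butylsalicylidene)cyclohexane-1,2-diaminato]manganese chloride, NaOCl and 4-phenylpyridine N-oxide in CH2Cl2 at 0 °C. The catalyst delivers oxygen to the 3R,4R face, syn to the aryl group. It returns to the route at 19 and makes no new compound (F0).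

**Step 11.** The benzylic C4–O bond of the lower unit may be hydrogenolysed if the boronate is lost early, and the ketals may cleave incompletely. The fallback replaces reductive cleavage by Lewis-acid dealkylation with a cation scavenger. It sets out from 21 and uses BCl3 and pentamethylbenzene in CH2Cl2 at −78 °C, then a MeOH/aqueous NaHCO3 quench that also frees the diol. It returns to the route at 23 and makes no new compound (F0).

## Further compounds

F1 | step 10 | (2R,3S,4S)-4β-benzylsulfanyl-2-[4-(benzyloxy)phenyl]-7,8-(diphenylmethylenedioxy)chroman-3-ol | C(c1ccccc1)Oc1ccc(cc1)[C@@H]1[C@H](O)[C@@H](SCc2ccccc2)c2ccc3OC(c4ccccc4)(c4ccccc4)Oc3c2O1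
F0 | step 9 | none | none
F0 | step 11 | none | none
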